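## Structural features

The target is a labd-7-ene: a trans-fused decalin (ring A: C1–C5 and C10; ring B: C5–C10) with a gem-dimethyl carbon C4, an angular methyl on C10 and a trisubstituted C7=C8 alkene carrying the C8 methyl. C9 bears a five-carbon chain (C11–C15, methyl on C13) whose terminal oxygen is acylated by (E)-ferulic acid. Three of the five stereocentres (C5, C10, C9) are contiguous around the ring fusion (5α-H, 10β-methyl, 9β-chain). The fourth, C2 (2α, equatorial OH), lies across ring A between the quaternary carbons C4 and C10, and the fifth, C13 (R), is isolated on the chain and cannot be set from the ring. The fragile parts are the cinnamate ester with its free phenol (base, nucleophiles, oxidants, dissolving metal) and the Δ7 alkene, which strong acid can move to Δ8 or Δ8(17); the ester is therefore attached last. The real difficulties are the quaternary C10 inside a trans fusion of correct absolute sense, an oxygen at C2 with no neighbouring group to direct it, and a regiodefined Δ7 alkene next to the C9 stereocentre. The key step exploits the fact that C4, with its two methyls and its bond to C5, is the isopropenyl carbon of (R)-carvone after uptake of one hydrogen atom and one bond to C3; a tertiary C4 radical therefore closes ring A onto a C1–C2–C3 arm on C10 and leaves on C2 an epimerisable acetyl group that becomes the 2α-oxygen. A stereochemical check shows that (R)-carvone supplies C5 with the 5α-hydrogen, and that the (R)-half-ester maps onto 13R only if its acid carbon becomes C11 and its ester carbon C15.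

## Logic of the disconnections

28 ⇒ 27 ⇒ 25 + 26. The C15–O acyl bond is cut, together with the Si–O bond at C2. This is the most labile bond, and cutting it removes the phenol, the ester and the cinnamate from every earlier step. The forward step must acylate with the carboxyl group of 26 and not its phenol, and the C2 hydroxyl must stay masked until afterwards.

25 ⇒ 24 ⇒ 23 ⇒ 22 ⇒ 21. No skeletal bond is cut. The C7–H bond is traced to a C7–O bond (23), the enol derivative to the regiodefined enolate 22, and the C9–H bond to the β-carbon of enone 21. One reduction thus fixes both the alkene position and C9, and C9 becomes sp2 in the precursor. The forward steps need protonation of C9 from the α face, enolate capture without equilibration, and two silyl ethers of different reactivity (primary at C15, secondary at C2).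

21 ⇒ 20 ⇒ 13 + 18 (through 19). The C9–C11 bond is cut, after a 1,3-transposition of oxygen from C7 back to C9. This divides the molecule into the fourteen-carbon bicyclic enone and the five-carbon chain that carries C13, so C13 is bought and not made. The forward step needs 1,2-addition of a primary alkyllithium to a hindered enone in which nothing else is electrophilic, which is why C2 carries a silyl ether and not the acetate.

18 ⇒ 17 ⇒ 16 ⇒ 15 ⇒ 14. Only C–I and C–O bonds at C11 and C15 are changed. The two termini of 14 are told apart by chemoselective reductions, acid first and ester second. The order is dictated by stereochemistry: the acid carbon must become the nucleophilic C11.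

13 ⇒ 12 ⇒ 11 ⇒ 10. The C2–O bond is traced to a C2–C(acyl) bond by an oxygen insertion with retention. This replaces an unguided oxygenation by an equatorial carbon substituent that can be equilibrated. The forward oxidation must choose the saturated methyl ketone over the conjugated C9 ketone and its alkene.

10 ⇒ 8 (through 9). The C3–C4 bond of ring A and one C–H bond of a C4 methyl are cut. The bicycle becomes a monocyclic cyclohexenone that already holds all sixteen carbons, C2 ceases to be a stereocentre, and C5 and C10 remain as the only stereocentres. The forward step needs hydrogen-atom transfer to the isopropenyl group only, 6-endo closure, and equilibration at C2.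

8 ⇒ 3 + 6 (through 7). The C1–C10 bond is cut. The quaternary C10 is then made by alkylation of a tetrasubstituted enolate on the face anti to the isopropenyl group. The forward step needs clean C-alkylation by addition–elimination, without proton transfer or further Michael addition.

3 ⇒ 1 (through 2) and 6 ⇒ 5 ⇒ 4. The C10–CH3 bond and, in the arm, the C1–C2 bond are cut. This leaves the chiral-pool enone 1, a methylating agent, the vinyl ketone 4 and a one-carbon aldehyde. The demands are regioselective α′-enolisation of 1 and a clean α-hydroxymethylation of 4.

## Other disconnections considered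

Alternative 1: The cut is through ring B at C7–C8 and C9–C10. In the forward step the achiral diene A1 (a 1-vinylcyclohexene with the C2 ketal) would add to the ynone A2 (C8≡C9 conjugated to a C11 carbonyl, C13 already in place) under a chiral oxazaborolidinium acid to give the 5,8-diene A3.
- In its favour: it is convergent, it creates the quaternary C10 by catalyst control from an achiral ring piece, and it reaches the full C20 skeleton in fewer operations than the chosen plan needs to reach 21. On convergence and skeletal step economy it is the better plan.
- Against it here: the s-cis form of A1 is strained by the C4 gem-dimethyl and the C10 methyl, the new bond is made at a fully substituted diene terminus, and an alkyne offers no endo/exo element, so face selection rests on remote shielding alone.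
- A3 then still needs four corrections: removal of the C11 oxygen, α-face reduction of C5=C6, transposition of C8=C9 to C7=C8 with C9–H set, and reduction of the C2 ketone to the equatorial alcohol against the intrinsic preference for hydride delivery from the open α face.
- Comparison: the chosen plan takes C5 from the chiral pool, sets C10 by substrate control and sets C9 and C2 under thermodynamic control. It is longer to the C20 stage but shorter and surer from there to 28.

Alternative 2: The cut is the C9–C10 bond plus the C5–H bond. In the forward step a Brønsted acid (SnCl4 with a hindered phenol) would protonate C5 of the ring alkene in the monocyclic diene A4 (E-configured C8=C9), and the C10 cation would be captured by C9 with loss of a C7 proton to give A5, which is the same compound as 24.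
- In its favour: one operation would set C5, C10 and C9, place the Δ7 alkene and land directly on 24. It would replace the whole sequence up to 24, including steps 13 to 16 with their redox work at C7 and C9, so on step economy after the ring closure it is clearly the better plan. The E-alkene also gives the equatorial C9 chain through a chair.
- Against it here: protonation must occur at a tetrasubstituted ring alkene in the presence of a more accessible trisubstituted chain alkene. The trans fusion needs hydrogen and C9 to add to the same face of the ring alkene, which a stepwise cation need not respect. Face selection rests on one remote silyloxy group at C2, the final proton loss can give Δ7, Δ8 or Δ8(17), and two silyl ethers must survive a strong acid.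
- A4 also needs its own enantioselective synthesis with C2, C13 and the E-alkene.
- Comparison: one cationic event with weak control over three centres stands against a radical closure whose fusion is preset and whose remaining centres each have their own control element. The alternative is potentially shorter overall, the chosen plan more predictable.

Key step: step 5

Remark on the chemistry: the C6 centre of 3 and the carbinol centre C9 of 20 are expected as epimer mixtures and are both erased later (steps 4 and 14), so the expected major epimer is drawn for each. TBS = tert-butyldimethylsilyl; labdane numbering is used for all bicyclic compounds.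

## Route

Step 1
Reactants: 1 (R)-(−)-carvone
Product: 3 trans-6-methylcarvone [(5R,6S)-2,6-dimethyl-5-(prop-1-en-2-yl)cyclohex-2-en-1-one; the cis 6R epimer accompanies it], via carvone lithium dienolate 2 (not isolated)
Conditions: LiN(iPr)2, THF, −78 °C; then MeI, −78 to 0 °C
Reagents that add atoms: iodomethane, CI
Why: Kinetic α′-deprotonation gives the cross-conjugated lithium dienolate, which is C-methylated at C6 (enolate alkylation); the epimer ratio at C6 does not matter because this centre is enolised again in step 4.

Step 2
Reactants: 4 methyl vinyl ketone (but-3-en-2-one)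
Product: 5 3-(hydroxymethyl)but-3-en-2-one
Conditions: aq. HCHO (excess), DABCO (cat.), THF, rt
Reagents that add atoms: formaldehyde, C=O
Why: Baylis–Hillman reaction: the amine adds to the vinyl ketone, the resulting enolate attacks formaldehyde and the amine is expelled; excess formaldehyde suppresses self-dimerisation of the vinyl ketone.

Step 3
Reactants: 5 3-(hydroxymethyl)but-3-en-2-one
Product: 6 2-methylidene-3-oxobutyl acetate
Conditions: Ac2O, pyridine, DMAP (cat.), CH2Cl2, 0 °C
Reagents that add atoms: acetic anhydride, CC(=O)OC(C)=O
Why: O-Acetylation of the primary allylic alcohol installs the leaving group needed for conjugate addition–elimination.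

Step 4
Reactants: 3 trans-6-methylcarvone (with its cis epimer); 6 2-methylidene-3-oxobutyl acetate
Product: 8 6-methyl-6-(2-acetylallyl)carvone [(5S,6S)-2,6-dimethyl-6-(2-methylidene-3-oxobutyl)-5-(prop-1-en-2-yl)cyclohex-2-en-1-one; arm trans to isopropenyl; methyl cis], via lithium enolate 7 (not isolated)
Conditions: LiN(iPr)2, THF, −78 to 0 °C; then added to 6 in THF, −78 to −20 °C
Reagents that add atoms: none
Why: The tetrasubstituted lithium enolate adds to the doubly activated alkene of 6 and acetate is expelled (SN2′-type addition–elimination on a Baylis–Hillman acetate), which restores the vinyl ketone in the new arm. The electrophile approaches anti to the neighbouring isopropenyl group, so the arm ends trans to it and the methyl cis, which fixes C10.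

Step 5
Reactants: 8 6-methyl-6-(2-acetylallyl)carvone
Product: 10 2α-acetyl-11-nordrim-7-en-9-one [(4aS,7S,8aS)-7-acetyl-2,5,5,8a-tetramethyl-4a,5,6,7,8,8a-hexahydronaphthalen-1(4H)-one; 5α-H; 10β-methyl; equatorial acetyl], via 2β-acetyl epimer 9 (not isolated)
Conditions: Fe(acac)3 (30 mol%), PhSiH3, EtOH/(CH2OH)2 (5:1), 60 °C; then K2CO3, MeOH, rt
Reagents that add atoms: none
Why: An iron hydride formed from Fe(acac)3 and PhSiH3 in ethanol transfers a hydrogen atom to the CH2 of the electron-rich isopropenyl group, which creates the second C4 methyl and a tertiary C4 radical. This nucleophilic radical adds to the unsubstituted terminus C3 of the tethered α-substituted vinyl ketone, a 6-endo-trig closure of ring A that forms C3–C4; the α-keto radical at C2 is then reduced by divalent iron to the enolate and protonated by the solvent. The closest known reaction type is the iron-hydride reductive coupling of 1,1-disubstituted alkenes with enones (hydrogen-atom-transfer-initiated Giese addition), including ring closures that form quaternary carbons. 5-exo attack is excluded because it would strike the fully substituted, polarity-mismatched α-carbon. The ring fusion is not created here: C5 and C10 already hold the two reacting arms trans on ring B, so only the trans-decalin can close. The one new stereocentre, C2, is under thermodynamic control: protonation from the open α face should first give the axial 2β-acetyl compound 9, which suffers two syn-axial methyls (on C4 and C10), and K2CO3 in methanol equilibrates it through the enol to the equatorial 2α epimer 10. The step needs chemoselective hydrogen-atom transfer to the isopropenyl group and not to either enone alkene, and this follows from alkene polarity.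

Step 6
Reactants: 10 2α-acetyl-11-nordrim-7-en-9-one
Product: 11 2α-acetoxy-11-nordrim-7-en-9-one
Conditions: mCPBA, CH2Cl2, 0 °C to rt
Reagents that add atoms: 3-chloroperbenzoic acid, OOC(=O)c1cccc(Cl)c1
Why: Baeyer–Villiger oxidation: the secondary ring carbon migrates in preference to methyl and with retention, so the equatorial acetyl becomes the 2α-acetate. The conjugated C9 ketone, flanked by the quaternary C10, and its electron-poor alkene are much less reactive towards the peracid.

Step 7
Reactants: 11 2α-acetoxy-11-nordrim-7-en-9-one
Product: 12 2α-hydroxy-11-nordrim-7-en-9-one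
Conditions: K2CO3 (cat.), MeOH, rt
Reagents that add atoms: none
Why: Base-catalysed transesterification removes the acetate, which would not survive the organolithium of step 13; the enone has no hydrogen on C10 and is unchanged.

Step 8
Reactants: 12 2α-hydroxy-11-nordrim-7-en-9-one
Product: 13 2α-(tert-butyldimethylsilyloxy)-11-nordrim-7-en-9-one
Conditions: TBSCl, imidazole, DMF, rt
Reagents that add atoms: tert-butyldimethylsilyl chloride, CC(C)(C)[Si](C)(C)Cl
Why: Silylation of the equatorial secondary alcohol gives an ether that tolerates the organolithium, the chromium oxidant and the dissolving metal of the following steps.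

Step 9
Reactants: 14 methyl hydrogen (R)-3-methylglutarate
Product: 15 methyl (R)-5-hydroxy-3-methylpentanoate
Conditions: BH3·SMe2, THF, 0 °C to rt; then H2O
Reagents that add atoms: none
Why: Borane reduces the free carboxylic acid much faster than the methyl ester, so the acid carbon (future C11) becomes CH2OH while the ester carbon (future C15) is kept; the stereocentre is not touched.

Step 10
Reactants: 15 methyl (R)-5-hydroxy-3-methylpentanoate
Product: 16 methyl (S)-5-iodo-3-methylpentanoate
Conditions: I2, PPh3, imidazole, CH2Cl2, 0 °C to rt
Reagents that add atoms: iodine, II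
Why: Appel-type iodination converts the primary alcohol into the iodide under neutral conditions that leave the ester alone; the descriptor changes only because of ligand priorities.

Step 11
Reactants: 16 methyl (S)-5-iodo-3-methylpentanoate
Product: 17 (S)-5-iodo-3-methylpentan-1-ol
Conditions: i-Bu2AlH, CH2Cl2, −78 to 0 °C
Reagents that add atoms: none
Why: The aluminium hydride reduces the methyl ester to the primary alcohol at low temperature, where a primary alkyl iodide is inert.

Step 12
Reactants: 17 (S)-5-iodo-3-methylpentan-1-ol
Product: 18 (S)-tert-butyl[(5-iodo-3-methylpentyl)oxy]dimethylsilane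
Conditions: TBSCl, imidazole, CH2Cl2, rt
Reagents that add atoms: tert-butyldimethylsilyl chloride, CC(C)(C)[Si](C)(C)Cl
Why: Standard silylation masks the future C15 oxygen as a primary silyl ether, which can later be removed in the presence of the secondary one at C2.

Step 13
Reactants: 18 (S)-tert-butyl[(5-iodo-3-methylpentyl)oxy]dimethylsilane; 13 2α-(tert-butyldimethylsilyloxy)-11-nordrim-7-en-9-one
Product: 20 (13R)-2α,15-bis(tert-butyldimethylsilyloxy)labd-7-en-9-ol (hydroxyl 9β and chain 9α in the epimer drawn), via alkyllithium 19 (not isolated)
Conditions: t-BuLi (2 equiv), Et2O/pentane, −78 °C; then 13, Et2O, −78 to 0 °C; H2O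
Reagents that add atoms: none
Why: Iodine–lithium exchange gives the primary alkyllithium without disturbing the silyl ether, and it adds 1,2 to the C9 carbonyl, which has no enolisable hydrogen on C10. Attack anti to the axial C10 methyl is expected, but the carbinol configuration is lost in step 14.

Step 14
Reactants: 20 (13R)-2α,15-bis(tert-butyldimethylsilyloxy)labd-7-en-9-ol
Product: 21 (13R)-2α,15-bis(tert-butyldimethylsilyloxy)labd-8-en-7-one
Conditions: [C5H5NH][CrO3Cl] (pyridinium chlorochromate), 4 Å molecular sieves, CH2Cl2, rt
Reagents that add atoms: pyridinium chlorochromate, [O-][Cr](=O)(=O)Cl.c1cc[nH+]cc1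
Why: Oxidative 1,3-transposition of a tertiary allylic alcohol: the chromate ester shifts from C9 to C7 by a [3,3] rearrangement and is oxidised there, giving the C7 ketone and the tetrasubstituted C8=C9 alkene that carries the chain.

Step 15
Reactants: 21 (13R)-2α,15-bis(tert-butyldimethylsilyloxy)labd-8-en-7-one
Product: 23 (13R)-2α,15-bis(tert-butyldimethylsilyloxy)labd-7-en-7-yl trifluoromethanesulfonate (9α-H), via lithium enolate 22 (not isolated)
Conditions: Li, NH3/THF, t-BuOH (1 equiv), −78 °C; isoprene; NH3 evaporated; then PhNTf2, THF, −78 °C to rt
Reagents that add atoms: N-phenylbis(trifluoromethanesulfonimide), O=S(=O)(N(c1ccccc1)S(=O)(=O)C(F)(F)F)C(F)(F)F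
Why: Dissolving-metal (Birch-type) reduction of the enone protonates the β-carbon C9 from the α face, axially and anti to the C10 methyl, which places the chain equatorial (9β). It leaves the regiodefined C7 enolate with its double bond at C7–C8, and O-triflation captures that regiochemistry.

Step 16
Reactants: 23 (13R)-2α,15-bis(tert-butyldimethylsilyloxy)labd-7-en-7-yl trifluoromethanesulfonate
Product: 24 (13R)-2α,15-bis(tert-butyldimethylsilyloxy)labd-7-ene
Conditions: Pd(OAc)2 (cat.), PPh3, HCO2H, Bu3N, DMF, 60 °C
Reagents that add atoms: none
Why: Palladium-catalysed formate reduction of the enol triflate (oxidative addition to zerovalent palladium, formate exchange, loss of CO2, reductive elimination) replaces C7–O by C7–H, keeps the alkene at C7–C8 and touches no stereocentre.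

Step 17
Reactants: 24 (13R)-2α,15-bis(tert-butyldimethylsilyloxy)labd-7-ene
Product: 25 (13R)-2α-(tert-butyldimethylsilyloxy)labd-7-en-15-ol
Conditions: camphorsulfonic acid (cat.), MeOH/CH2Cl2, 0 °C
Reagents that add atoms: none
Why: Acid-catalysed methanolysis cleaves the unhindered primary silyl ether much faster than the secondary one at C2, which is flanked by two neopentyl-type methylenes.

Step 18
Reactants: 25 (13R)-2α-(tert-butyldimethylsilyloxy)labd-7-en-15-ol; 26 (E)-ferulic acid
Product: 27 (13R)-2α-(tert-butyldimethylsilyloxy)labd-7-en-15-yl (E)-ferulate
Conditions: PPh3, DIAD, THF, 0 °C to rt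
Reagents that add atoms: none
Why: Mitsunobu esterification: the primary alcohol is activated as its alkoxyphosphonium ion and displaced by the carboxylate of 26, which is far more acidic than the phenol and so is the nucleophile; no stereocentre is involved and the E-alkene is not touched.

Step 19
Reactants: 27 (13R)-2α-(tert-butyldimethylsilyloxy)labd-7-en-15-yl (E)-ferulate
Product: 28 (13R)-labd-7-ene-2α,15-diol 15-(E)-ferulate (CNP0175017.1)
Conditions: HF·pyridine, pyridine, THF, 0 °C to rt
Reagents that add atoms: none
Why: Fluoride cleaves the remaining Si–O bond under buffered, mildly acidic conditions that spare the cinnamate ester, the phenol and the trisubstituted alkene, and so releases the 2α-alcohol.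

## Compound list

1 | (R)-(−)-carvone | CC(=C)[C@@H]1CC=C(C)C(=O)C1 | starting material
2 | carvone lithium dienolate | CC(=C)[C@@H]1CC=C(C)C(O[Li])=C1 | intermediate (not isolated)
3 | trans-6-methylcarvone, (5R,6S)-2,6-dimethyl-5-(prop-1-en-2-yl)cyclohex-2-en-1-one (cis epimer accompanies) | O=C1C(C)=CC[C@@H](C(C)=C)[C@@H]1C | intermediate
4 | methyl vinyl ketone | CC(=O)C=C | starting material
5 | 3-(hydroxymethyl)but-3-en-2-one | CC(=O)C(=C)CO | intermediate
6 | 2-methylidene-3-oxobutyl acetate | CC(=O)OCC(=C)C(C)=O | intermediate
7 | lithium enolate of 6-methylcarvone | CC(=C)[C@@H]1CC=C(C)C(O[Li])=C1C | intermediate (not isolated)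
8 | 6-methyl-6-(2-acetylallyl)carvone, (5S,6S), arm trans to isopropenyl | O=C1C(C)=CC[C@@H](C(C)=C)[C@]1(C)CC(=C)C(C)=O | intermediate
9 | 2β-acetyl-11-nordrim-7-en-9-one (axial acetyl) | O=C2C(C)=CC[C@H]3C(C)(C)C[C@@H](C(C)=O)C[C@]23C | intermediate (not isolated)
10 | 2α-acetyl-11-nordrim-7-en-9-one, (4aS,7S,8aS)-7-acetyl-2,5,5,8a-tetramethyl-4a,5,6,7,8,8a-hexahydronaphthalen-1(4H)-one | O=C2C(C)=CC[C@H]3C(C)(C)C[C@H](C(C)=O)C[C@]23C | intermediate
11 | 2α-acetoxy-11-nordrim-7-en-9-one | O=C2C(C)=CC[C@H]3C(C)(C)C[C@H](OC(C)=O)C[C@]23C | intermediate
12 | 2α-hydroxy-11-nordrim-7-en-9-one | O=C2C(C)=CC[C@H]3C(C)(C)C[C@H](O)C[C@]23C | intermediate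
13 | 2α-(tert-butyldimethylsilyloxy)-11-nordrim-7-en-9-one | O=C2C(C)=CC[C@H]3C(C)(C)C[C@H](O[Si](C)(C)C(C)(C)C)C[C@]23C | intermediate
14 | methyl hydrogen (R)-3-methylglutarate | COC(=O)C[C@H](C)CC(=O)O | starting material
15 | methyl (R)-5-hydroxy-3-methylpentanoate | COC(=O)C[C@H](C)CCO | intermediate
16 | methyl (S)-5-iodo-3-methylpentanoate | COC(=O)C[C@H](C)CCI | intermediate
17 | (S)-5-iodo-3-methylpentan-1-ol | OCC[C@H](C)CCI | intermediate
18 | (S)-tert-butyl[(5-iodo-3-methylpentyl)oxy]dimethylsilane | CC(C)(C)[Si](C)(C)OCC[C@H](C)CCI | intermediate
19 | (R)-[5-(tert-butyldimethylsilyloxy)-3-methylpentyl]lithium | CC(C)(C)[Si](C)(C)OCC[C@H](C)CC[Li] | intermediate (not isolated)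
20 | (13R)-2α,15-bis(tert-butyldimethylsilyloxy)labd-7-en-9-ol (9β-OH, 9α-chain drawn) | CC(C)(C)[Si](C)(C)OCC[C@H](C)CC[C@]2(O)C(C)=CC[C@H]3C(C)(C)C[C@H](O[Si](C)(C)C(C)(C)C)C[C@]23C | intermediate
21 | (13R)-2α,15-bis(tert-butyldimethylsilyloxy)labd-8-en-7-one | CC(C)(C)[Si](C)(C)OCC[C@H](C)CCC2=C(C)C(=O)C[C@H]3C(C)(C)C[C@H](O[Si](C)(C)C(C)(C)C)C[C@]23C | intermediate
22 | lithium (13R)-2α,15-bis(tert-butyldimethylsilyloxy)labd-7-en-7-olate (9α-H) | CC(C)(C)[Si](C)(C)OCC[C@H](C)CC[C@H]2C(C)=C(O[Li])C[C@H]3C(C)(C)C[C@H](O[Si](C)(C)C(C)(C)C)C[C@]23C | intermediate (not isolated)
23 | (13R)-2α,15-bis(tert-butyldimethylsilyloxy)labd-7-en-7-yl trifluoromethanesulfonate | CC(C)(C)[Si](C)(C)OCC[C@H](C)CC[C@H]2C(C)=C(OS(=O)(=O)C(F)(F)F)C[C@H]3C(C)(C)C[C@H](O[Si](C)(C)C(C)(C)C)C[C@]23C | intermediate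
24 | (13R)-2α,15-bis(tert-butyldimethylsilyloxy)labd-7-ene | CC(C)(C)[Si](C)(C)OCC[C@H](C)CC[C@H]2C(C)=CC[C@H]3C(C)(C)C[C@H](O[Si](C)(C)C(C)(C)C)C[C@]23C | intermediate
25 | (13R)-2α-(tert-butyldimethylsilyloxy)labd-7-en-15-ol | OCC[C@H](C)CC[C@H]2C(C)=CC[C@H]3C(C)(C)C[C@H](O[Si](C)(C)C(C)(C)C)C[C@]23C | intermediate
26 | (E)-ferulic acid | COc1cc(/C=C/C(=O)O)ccc1O | starting material
27 | (13R)-2α-(tert-butyldimethylsilyloxy)labd-7-en-15-yl (E)-ferulate | COc1cc(/C=C/C(=O)OCC[C@H](C)CC[C@H]2C(C)=CC[C@H]3C(C)(C)C[C@H](O[Si](C)(C)C(C)(C)C)C[C@]23C)ccc1O | intermediate
28 | (13R)-labd-7-ene-2α,15-diol 15-(E)-ferulate, CNP0175017.1 | COc1cc(/C=C/C(=O)OCC[C@H](C)CC[C@H]2C(C)=CC[C@H]3C(C)(C)C[C@H](O)C[C@]23C)ccc1O | target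

## Step count and least certain steps

Total step count: 19. Longest linear sequence: 14 steps (steps 2, 3, 4 to 8 and 13 to 19, counted from 4). The branch from 1 (steps 1, 4 to 8 and 13 to 19) has 13 steps, and the branch from 14 (steps 9 to 19) has 11 steps.

Step 5 (key step). The most likely failure is reduction of the C4 radical before it closes (net hydrogenation of the isopropenyl group). Competing hydrogen-atom transfer to the vinyl ketone and intermolecular Giese addition leading to oligomers are also possible, because the acceptor is a reactive α-methylene ketone. The fallback sets out from 8. Markovnikov hydrobromination of the isopropenyl group (HBr, AcOH, 0 °C, then a brief Et3N treatment that reverses any conjugate addition of HBr to the vinyl ketone) should give the tertiary bromide F1. Slow addition of Bu3SnH with AIBN in benzene at 80 °C generates the same C4 radical by bromine abstraction and closes ring A by the same 6-endo addition. After K2CO3/MeOH equilibration at C2 the route is rejoined at 10.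

Step 4. The likely failures are proton transfer from the methyl ketone of 6 to the hindered enolate and further Michael addition of enolate to the vinyl ketone of the product, both of which consume material as oligomers. The fallback sets out from 3. Alkylation of its lithium enolate with 2,3-dibromopropene, anti to the isopropenyl group, gives the 2-bromoallyl ketone F2. Nozaki–Hiyama–Kishi coupling with acetaldehyde (CrCl2, NiCl2 cat., DMF), which tolerates ketones, gives the allylic alcohol F3 as both carbinol epimers. Oxidation with MnO2 rejoins the route at 8.

Step 14. The likely failures are dehydration of the hindered tertiary allylic alcohol to dienes under the acidic chromium reagent, or slow rearrangement of the chromate ester. The fallback sets out from 20 and separates the two events. A catalytic perrhenate ester (O3ReOSiPh3, Et2O, 0 °C) moves the hydroxyl from C9 to C7 and gives the secondary allylic alcohol F4 with the more substituted alkene. MnO2 then oxidises it, and the route is rejoined at 21.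

Step 15. The likely failures are loss of the enolate regiochemistry by proton exchange before capture, incomplete O-sulfonylation, or over-reduction of the carbonyl. The fallback sets out from 21. The same lithium/ammonia reduction is quenched with NH4Cl to give the saturated ketone F5 (9α-H, equatorial 8α-methyl). Tf2O with 2,6-di-tert-butyl-4-methylpyridine in CH2Cl2, conditions that favour the more substituted enol triflate, then rejoins the route at 23.

Step 18. The likely failure is alkylation of the phenol oxygen in competition with the carboxylate when the reagents are in excess. The fallback sets out from 25. Carbodiimide esterification (EDC·HCl, DMAP, CH2Cl2) with purchased 4-O-acetylferulic acid gives the aryl acetate F6. Selective aminolysis of the phenolic acetate with pyrrolidine at 0 °C rejoins the route at 27.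

## Further compounds

F1 | step 5 | tertiary bromide, 5-(2-bromopropan-2-yl)-2,6-dimethyl-6-(2-methylidene-3-oxobutyl)cyclohex-2-en-1-one (arm trans to the bromoalkyl group) | O=C1C(C)=CC[C@@H](C(C)(C)Br)[C@]1(C)CC(=C)C(C)=O
F2 | step 4 | 6-(2-bromoallyl)-6-methylcarvone (arm trans to isopropenyl) | O=C1C(C)=CC[C@@H](C(C)=C)[C@]1(C)CC(Br)=C
F3 | step 4 | 6-(3-hydroxy-2-methylidenebutyl)-6-methylcarvone (both carbinol epimers; carbinol centre left open) | O=C1C(C)=CC[C@@H](C(C)=C)[C@]1(C)CC(=C)C(C)O
F4 | step 14 | (13R)-2α,15-bis(tert-butyldimethylsilyloxy)labd-8-en-7-ol (7β-ol drawn; either C7 epimer serves) | CC(C)(C)[Si](C)(C)OCC[C@H](C)CCC2=C(C)[C@@H](O)C[C@H]3C(C)(C)C[C@H](O[Si](C)(C)C(C)(C)C)C[C@]23C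
F5 | step 15 | (13R)-2α,15-bis(tert-butyldimethylsilyloxy)labdan-7-one (9α-H, 8α-methyl) | CC(C)(C)[Si](C)(C)OCC[C@H](C)CC[C@H]2[C@H](C)C(=O)C[C@H]3C(C)(C)C[C@H](O[Si](C)(C)C(C)(C)C)C[C@]23C
F6 | step 18 | (13R)-2α-(tert-butyldimethylsilyloxy)labd-7-en-15-yl (E)-4-O-acetylferulate | COc1cc(/C=C/C(=O)OCC[C@H](C)CC[C@H]2C(C)=CC[C@H]3C(C)(C)C[C@H](O[Si](C)(C)C(C)(C)C)C[C@]23C)ccc1OC(C)=O
A1 | alternative 1 | 7,9,9-trimethyl-8-vinyl-1,4-dioxaspiro[4.5]dec-7-ene (ring A diene) | C=CC1=C(C)CC2(OCCO2)CC1(C)C
A2 | alternative 1 | (S)-8-(tert-butyldimethylsilyloxy)-6-methyloct-2-yn-4-one (ynone) | CC#CC(=O)C[C@@H](C)CCO[Si](C)(C)C(C)(C)C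
A3 | alternative 1 | 11-oxolabda-5,8-diene 2-ethylene ketal 15-tert-butyldimethylsilyl ether | CC(C)(C)[Si](C)(C)OCC[C@H](C)CC(=O)C2=C(C)CC=C3C(C)(C)CC4(OCCO4)C[C@]23C
A4 | alternative 2 | monocyclic 5(10),8(E)-diene bis(tert-butyldimethylsilyl) ether (ring A with C2 silyloxy; chain on C5) | CC1=C(CC/C(C)=C/CC[C@@H](C)CCO[Si](C)(C)C(C)(C)C)C(C)(C)C[C@H](O[Si](C)(C)C(C)(C)C)C1
A5 | alternative 2 | (13R)-2α,15-bis(tert-butyldimethylsilyloxy)labd-7-ene (identical with 24) | CC(C)(C)[Si](C)(C)OCC[C@H](C)CC[C@H]2C(C)=CC[C@H]3C(C)(C)C[C@H](O[Si](C)(C)C(C)(C)C)C[C@]23C
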